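# Proposed synthesis of furofuran lignan 14 (CNP0181235.1) by oxidative β–β dimerisation of a 5-benzyloxy monolignol

## The problem

Target 14 is a furofuran lignan: a cis-fused 3,7-dioxabicyclo[3.3.0]octane built from two C6C3 units joined C8–C8', with the C9 oxygen of each unit bonded to the benzylic C7 of the other and both aryl groups exo. The four contiguous stereocentres are (7S,8R,7'S,8'R), i.e. (1S,3aR,4S,6aR) in furo[3,4-c]furan numbering. The cis fusion is forced by the bicycle and the exo aryl groups are the preferred arrangement once C8 and C8' are fixed, so the relative configuration follows from the ring-fusion pair. The absolute configuration of that pair has no internal source. Ring A (3-hydroxy-4,5-dimethoxyphenyl) and ring B (3,4,5-trimethoxyphenyl) differ by one O-methyl group, so 14 is the mono-methyl ether of a C2-symmetric bisphenol and two homotopic phenols must be told apart. The fragile elements are the two benzylic C7–O bonds, which ionise under protic or Lewis acids (epimerisation to the endo series, ring opening) and can be lost on prolonged hydrogenolysis, and the electron-rich rings with their free phenol, which do not tolerate strong oxidants. The enabling feature is that each half is a cinnamyl alcohol with oxygen at C4 (para to the side chain) and at both C3 and C5: with O4 as a free phenol, one-electron oxidation puts spin on C8, the flanking alkoxy groups close off coupling through the ring, and each C9 hydroxyl can add to the partner's C7 once C8–C8' exists.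

## Retrosynthesis

**14 to 13.** The O–CH3 bond at the meta oxygen of ring B is cut first. This exposes bisphenol 13, whose two halves are identical, so the whole skeleton can come from one monomer. Keeping the rings different further back would mean joining two unlike halves, which moves the statistical problem into the skeleton-forming step. The forward reaction is a mono-methylation of two homotopic, electronically independent phenols. It is statistical, but unreacted 13 can be recycled.

**13 to 12 to 11.** The two meta phenols of 13 are masked as benzyl ethers (12) and the two para methyl ethers are cut back to free phenols (11). The para phenol must be free for the oxidative coupling. The meta oxygen must be blocked, because a free catechol would be oxidised to an ortho-quinone instead. The benzyl group also keeps the second ortho position of the phenol occupied. The forward steps are an exhaustive methylation and a double hydrogenolysis, both on C2-symmetric substrates and therefore free of selectivity questions.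

**11 to 10.** The single enantiomer 11 is traced to racemate 10 by separation of antipodes. The plant proteins that steer this radical coupling are reported to act on the guaiacyl-type radical (C5 unsubstituted) and to leave 3,5-disubstituted monolignols uninfluenced. Monolignol 7, with a benzyloxy group at C5, is further still from their native substrate. Absolute control is therefore not asked of the coupling. It is imposed immediately afterwards, on the cheapest chiral intermediate, by chromatography on a chiral stationary phase.

**10 to two molecules of 7.** Three bonds are cut at once: C8–C8', C7–O9' and C7'–O9. This removes both rings and all four stereocentres and leaves the achiral monolignol 7. Cutting one tetrahydrofuran ring at a time, or the aryl–C7 bonds, would leave a chiral C8/C8' fragment still to be made. The forward reaction passes through phenoxyl radical 8 and bis(quinone methide) 9. It must couple only through C8 (secured by the OMe and OBn groups ortho to the phenol) and must close both rings with exo aryl groups (inherent to the bicycle).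

**7 to 6 to 4 and 5.** The allylic alcohol is taken back to ethyl cinnamate 6, and the C7=C8 double bond is cut to aldehyde 4 and stabilised ylide 5. The ylide tolerates the free phenol, so no phenol protection is needed. The forward steps are an E-selective Wittig olefination and a 1,2-reduction of the ester.

**4 to 1 and 2.** The benzyl–oxygen bond is cut to 5-hydroxyvanillin 1 and benzyl bromide 2. The forward reaction must alkylate the oxygen meta to the formyl group and leave the more acidic para oxygen free. This is done through the dianion.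

## Roads not taken

**Alternative 1:** two-directional double syn-aldol. The cut is at C7–C8 and C7'–C8'. The bis-boron enolate of succinyl bis-imide A2 (Bu2BOTf, iPr2NEt) would add to two molecules of aldehyde A3 to give bis-aldol A1 with all four centres set and no ring closed. Reduction to tetraol A4 and double ring closure would then reach 12.
- Merit: absolute configuration comes from the auxiliary, so no material is lost to a resolution. In this respect it is better than the chosen plan.
- Weak points: a 1,4-dicarbonyl must be enolised twice; the first aldolate can lactonise onto the neighbouring imide; the second aldol is a double-stereodifferentiating event next to a new stereocentre. The rings still have to be made in two further steps, and the hydrogenolysis and statistical mono-methylation remain.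
- Comparison: the chosen plan sets against it a precedented step that makes three bonds, two rings and four centres from an achiral monomer, with no stoichiometric auxiliary or cryogenic boron chemistry, and a loss to resolution that falls early.

**Alternative 2:** Baeyer–Villiger ring expansion. The cut is at O–C7 of one ring. mCPBA would insert oxygen between the ketone carbon and the benzylic carbon of cyclobutanone A6 to give bis-lactone A5; the benzylic carbon migrates with retention.
- Merit: the two aryl groups are different from the outset (one benzyl ether only), so the final hydrogenolysis gives the target directly and the statistical methylation disappears. This is a real advantage over the chosen plan.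
- Weak points: the difficulty moves into A6, a strained bicycle with four contiguous centres and two different aryl groups, which the key step does nothing to assemble. Both lactone carbonyls of A5 must later be reduced and the ethers re-closed, which reopens the ring just made and exposes both benzylic centres.
- Comparison: the chosen plan is much shorter and builds the final rings directly; it pays with one statistical step on a recyclable bisphenol.

**Alternative 3:** double exo-arylation of a bis-lactol. The cut is at both aryl–C7 bonds. BF3·OEt2 would ionise both acetates of bis-lactol diacetate A8, and aryltrifluoroborate A9 would deliver its aryl group to the convex face twice, giving A7, which has the structure of 12.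
- Merits: it is convergent, the exo selectivity is credible, and the absolute configuration would reside in a small core, so no resolution is needed if A8 is enantiopure.
- Weak points: the product's benzylic ethers carry electron-rich aryl groups and are labile to the same Lewis acid. The trialkoxyarene can attack through its ring carbons ortho to alkoxy instead of at the boron-bearing carbon. Enantiopure A8 needs a synthesis of its own. The product is C2-symmetric, so hydrogenolysis and mono-methylation remain as in the chosen plan.
- Comparison: the chosen plan never exposes the furofuran to a Lewis acid and makes the core in one step; it has to accept the resolution in exchange.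

Key step: step 4

## Route

Assumption: 1, 2, 5 and Trametes versicolor laccase are taken as commercial, and racemate 10 is represented by the SMILES of its (1S,3aR,4S,6aR) enantiomer.

Step 1
Reactants: 1 5-hydroxyvanillin (3,4-dihydroxy-5-methoxybenzaldehyde); 2 benzyl bromide
Product: 4 3-(benzyloxy)-4-hydroxy-5-methoxybenzaldehyde, via disodium dianion of 5-hydroxyvanillin 3 (not isolated)
Conditions: NaH (2.2 equiv), DMSO, 20 °C, Ar; then 2 (1.0 equiv), 20 °C; aq. HCl
Reagents that add atoms: none
Why: Williamson etherification of a catechol dianion: in 3 the oxide para to the formyl group is delocalised into the carbonyl and flanked by two oxygen substituents, so the more basic, less hindered oxide meta to the formyl group should take the single equivalent of benzyl bromide, as established for 3,4-dihydroxybenzaldehydes.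

Step 2
Reactants: 4 3-(benzyloxy)-4-hydroxy-5-methoxybenzaldehyde; 5 ethyl (triphenyl-λ5-phosphanylidene)acetate
Product: 6 ethyl (E)-3-[3-(benzyloxy)-4-hydroxy-5-methoxyphenyl]prop-2-enoate
Conditions: 5 (1.5 equiv), toluene, 110 °C
Reagents that add atoms: none
Why: Wittig olefination with a stabilised ylide, which is compatible with free para-hydroxybenzaldehydes and should give the E-cinnamate selectively.

Step 3
Reactants: 6 ethyl (E)-3-[3-(benzyloxy)-4-hydroxy-5-methoxyphenyl]prop-2-enoate
Product: 7 (E)-3-(benzyloxy)-4-hydroxy-5-methoxycinnamyl alcohol, i.e. 2-(benzyloxy)-4-[(E)-3-hydroxyprop-1-en-1-yl]-6-methoxyphenol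
Conditions: iBu2AlH (4.5 equiv), toluene, 0 °C; EtOH, then aq. KNaC4H4O6
Reagents that add atoms: none
Why: DIBAL-H 1,2-reduction of an α,β-unsaturated ester to the allylic alcohol, the standard way from cinnamate esters to monolignols; the phenol only consumes one equivalent of hydride as its aluminium phenoxide, and the alkene and benzyl ether are not touched.

Step 4
Reactants: 7 (E)-3-(benzyloxy)-4-hydroxy-5-methoxycinnamyl alcohol (two molecules)
Product: 10 rac-(1S,3aR,4S,6aR)-1,4-bis[3-(benzyloxy)-4-hydroxy-5-methoxyphenyl]tetrahydro-1H,3H-furo[3,4-c]furan (racemate; exo,exo; cis-fused), via monolignol phenoxyl radical 8 (not isolated), via C8–C8' bis(quinone methide) 9 (not isolated)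
Conditions: laccase (Trametes versicolor), air (O2), NaOAc buffer (pH 5)/acetone 2:1, 25 °C
Reagents that add atoms: none
Why: The laccase, a multicopper oxidase, uses O2 to take one electron and one proton from the para phenol of 7, giving radical 8 with spin shared between O4, the ring carbons ortho to it (both blocked, by OMe and OBn) and the side-chain carbon C8. Two radicals 8 combine C8–C8' to bis(quinone methide) 9, and each C9 hydroxyl then adds to the C7 quinone methide carbon of the other half: two 5-exo-trig oxa-1,6-additions that restore both aromatic rings and close the two tetrahydrofuran rings. The closest known reaction type is the laccase/O2 or peroxidase/H2O2 dehydrodimerisation of sinapyl alcohol to syringaresinol, from whose substrate 7 differs only by a benzyloxy in place of one methoxy group. The C8/C8' pair is set in the radical combination, since only the C2-symmetric (like) bis(quinone methide) can close both rings into the cis-fused bicycle that the [3.3.0] skeleton demands. C7 and C7' are set in the ring closures, where each aryl group should take the exo position, trans to the substituent on the adjacent ring-fusion carbon, which is also the thermodynamically preferred arrangement. The enzyme acts only as oxidant and the radicals couple free in solution, so no absolute control is expected and 10 should form as the racemate. The selectivity needed is regiochemical (8–8' over 8–5 and 8–O–4); the alkoxy groups at C3 and C5 exclude 8–5 coupling and hinder the phenoxyl oxygen. Precipitation of the dimer from the aqueous medium should limit its further oxidation.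

Step 5
Reactants: 10 rac-(1S,3aR,4S,6aR)-1,4-bis[3-(benzyloxy)-4-hydroxy-5-methoxyphenyl]tetrahydro-1H,3H-furo[3,4-c]furan
Product: 11 (1S,3aR,4S,6aR)-1,4-bis[3-(benzyloxy)-4-hydroxy-5-methoxyphenyl]tetrahydro-1H,3H-furo[3,4-c]furan (single enantiomer)
Conditions: preparative HPLC, cellulose tris(3,5-dimethylphenylcarbamate) on silica, hexane/EtOH, 25 °C
Reagents that add atoms: none
Why: Chromatographic resolution of enantiomers on a polysaccharide carbamate phase, the usual way of separating the antipodes of phenolic furofuran lignans; no stereocentre is made or touched, and the (7S,8R,7'S,8'R) antipode is to be identified by circular dichroism against furofuran lignans of known configuration.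

Step 6
Reactants: 11 (1S,3aR,4S,6aR)-1,4-bis[3-(benzyloxy)-4-hydroxy-5-methoxyphenyl]tetrahydro-1H,3H-furo[3,4-c]furan
Product: 12 (1S,3aR,4S,6aR)-1,4-bis[3-(benzyloxy)-4,5-dimethoxyphenyl]tetrahydro-1H,3H-furo[3,4-c]furan
Conditions: MeI (5 equiv), K2CO3 (4 equiv), DMF, 25 °C
Reagents that add atoms: iodomethane, CI
Why: Williamson O-methylation of both 2,6-dialkoxyphenols (phenoxide SN2 on MeI); the basic medium leaves the acid-sensitive benzylic ethers and all four stereocentres untouched.

Step 7
Reactants: 12 (1S,3aR,4S,6aR)-1,4-bis[3-(benzyloxy)-4,5-dimethoxyphenyl]tetrahydro-1H,3H-furo[3,4-c]furan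
Product: 13 5,5'-[(1S,3aR,4S,6aR)-tetrahydro-1H,3H-furo[3,4-c]furan-1,4-diyl]bis(2,3-dimethoxyphenol)
Conditions: H2 (1 atm), 10% Pd/C, EtOAc, 20 °C, stopped after uptake of 2 equiv H2
Reagents that add atoms: none
Why: Heterogeneous hydrogenolysis of aryl benzyl ethers, which in neutral ethyl acetate should cleave well before the dialkyl benzylic C7–O bonds of the bicycle, as in the deprotection of other 2-aryltetrahydrofuran lignans; acid is excluded so that C7 and C7' are not epimerised.

Step 8
Reactants: 13 5,5'-[(1S,3aR,4S,6aR)-tetrahydro-1H,3H-furo[3,4-c]furan-1,4-diyl]bis(2,3-dimethoxyphenol)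
Product: 14 5-[(1S,3aR,4S,6aR)-4-(3,4,5-trimethoxyphenyl)tetrahydro-1H,3H-furo[3,4-c]furan-1-yl]-2,3-dimethoxyphenol (target)
Conditions: MeI (0.7 equiv), K2CO3 (1.0 equiv), DMF, 20 °C; unreacted 13 recovered and resubmitted
Reagents that add atoms: iodomethane, CI
Why: Williamson mono-O-methylation with limiting MeI; the two phenols are homotopic and remote, so methylation of either gives the same 14 and the distribution is statistical, with 14, recovered 13 and the doubly methylated by-product differing by one phenol each and therefore separable on silica.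

## Compound list

1 | 5-hydroxyvanillin (3,4-dihydroxy-5-methoxybenzaldehyde) | COc1cc(C=O)cc(O)c1O | starting material
2 | benzyl bromide | BrCc1ccccc1 | starting material
3 | disodium dianion of 5-hydroxyvanillin (disodium 5-formyl-3-methoxybenzene-1,2-diolate) | COc1cc(C=O)cc([O-])c1[O-].[Na+].[Na+] | intermediate (not isolated)
4 | 3-(benzyloxy)-4-hydroxy-5-methoxybenzaldehyde | COc1cc(C=O)cc(OCc2ccccc2)c1O | intermediate
5 | ethyl (triphenyl-λ5-phosphanylidene)acetate | CCOC(=O)C=P(c1ccccc1)(c1ccccc1)c1ccccc1 | starting material
6 | ethyl (E)-3-[3-(benzyloxy)-4-hydroxy-5-methoxyphenyl]prop-2-enoate | CCOC(=O)/C=C/c1cc(OC)c(O)c(OCc2ccccc2)c1 | intermediate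
7 | (E)-3-(benzyloxy)-4-hydroxy-5-methoxycinnamyl alcohol | OC/C=C/c1cc(OC)c(O)c(OCc2ccccc2)c1 | intermediate
8 | phenoxyl radical of 7 | OC/C=C/c1cc(OC)c([O])c(OCc2ccccc2)c1 | intermediate (not isolated)
9 | rac-(2R,3R)-2,3-bis{[3-(benzyloxy)-5-methoxy-4-oxocyclohexa-2,5-dien-1-ylidene]methyl}butane-1,4-diol, the C8–C8' bis(quinone methide); exocyclic alkene geometry undefined | OC[C@H](C=C1C=C(OC)C(=O)C(OCc2ccccc2)=C1)[C@@H](C=C1C=C(OC)C(=O)C(OCc2ccccc2)=C1)CO | intermediate (not isolated)
10 | rac-(1S,3aR,4S,6aR)-1,4-bis[3-(benzyloxy)-4-hydroxy-5-methoxyphenyl]tetrahydro-1H,3H-furo[3,4-c]furan (racemate, one enantiomer drawn) | COc1cc([C@H]2OC[C@H]3[C@@H]2CO[C@@H]3c4cc(OC)c(O)c(OCc5ccccc5)c4)cc(OCc6ccccc6)c1O | intermediate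
11 | (1S,3aR,4S,6aR)-1,4-bis[3-(benzyloxy)-4-hydroxy-5-methoxyphenyl]tetrahydro-1H,3H-furo[3,4-c]furan (single enantiomer) | COc1cc([C@H]2OC[C@H]3[C@@H]2CO[C@@H]3c4cc(OC)c(O)c(OCc5ccccc5)c4)cc(OCc6ccccc6)c1O | intermediate
12 | (1S,3aR,4S,6aR)-1,4-bis[3-(benzyloxy)-4,5-dimethoxyphenyl]tetrahydro-1H,3H-furo[3,4-c]furan | COc1cc([C@H]2OC[C@H]3[C@@H]2CO[C@@H]3c4cc(OC)c(OC)c(OCc5ccccc5)c4)cc(OCc6ccccc6)c1OC | intermediate
13 | 5,5'-[(1S,3aR,4S,6aR)-tetrahydro-1H,3H-furo[3,4-c]furan-1,4-diyl]bis(2,3-dimethoxyphenol) | COc1cc([C@H]2OC[C@H]3[C@@H]2CO[C@@H]3c4cc(OC)c(OC)c(O)c4)cc(O)c1OC | intermediate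
14 | 5-[(1S,3aR,4S,6aR)-4-(3,4,5-trimethoxyphenyl)tetrahydro-1H,3H-furo[3,4-c]furan-1-yl]-2,3-dimethoxyphenol | COc1cc([C@H]2OC[C@H]3[C@@H]2CO[C@@H]3c2cc(OC)c(OC)c(OC)c2)cc(O)c1OC | target

## Step count and least certain steps

Total step count: 8. Longest linear sequence: 8 steps (1 to 14).

**Step 4 (key step).** The radical coupling may leak into 8–O–4 products and oligomers, and the phenolic dimer may be re-oxidised. The low water solubility of the benzyl ether aggravates this, because it forces a co-solvent content that slows the enzyme. The fallback leaves the alcohol oxidation level and sets out from 6. Saponification (LiOH, aqueous THF) gives (E)-3-[3-(benzyloxy)-4-hydroxy-5-methoxyphenyl]prop-2-enoic acid F1. The classical oxidative coupling of 4-hydroxycinnamic acids (FeCl3, O2, aqueous acetone) should convert it into the racemic exo,exo-dilactone 1,4-bis[3-(benzyloxy)-4-hydroxy-5-methoxyphenyl]tetrahydro-1H,3H-furo[3,4-c]furan-3,6-dione F2. Excess LiAlH4 in THF reduces this to the racemic tetraol 2,3-bis{[3-(benzyloxy)-4-hydroxy-5-methoxyphenyl](hydroxy)methyl}butane-1,4-diol F3. Acid-catalysed double cyclodehydration (catalytic camphorsulfonic acid, CH2Cl2), which runs through the para-hydroxybenzylic cations and settles on the exo,exo isomer, comes back to the route at 10.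

**Step 5.** Discrimination of the antipodes on the stationary phase may be too weak, or the loading too low, for preparative work. The fallback sets out from 10 and uses covalent diastereomers. Acylation of both phenols with (1S)-camphanoyl chloride (Et3N, DMAP, CH2Cl2) gives the bis[(1S)-camphanate] of the (1S,3aR,4S,6aR) antipode F4 together with the bis[(1S)-camphanate] of the (1R,3aS,4R,6aS) antipode F5. These are separated by crystallisation or silica chromatography. Methanolysis of F4 (K2CO3, MeOH) comes back to the route at 11.

**Step 8.** Over-alkylation and incomplete conversion are inherent to a statistical reaction, so at best about half of 13 can be converted per pass. The fallback sets out from 7 and moves the desymmetrisation into the coupling, where it can be biased by stoichiometry. Co-oxidation of 7 with an excess of commercial sinapyl alcohol F6 under the conditions of step 4 should give the racemic cross-dimer 4-[4-(3-(benzyloxy)-4-hydroxy-5-methoxyphenyl)tetrahydro-1H,3H-furo[3,4-c]furan-1-yl]-2,6-dimethoxyphenol F7. Any 10 formed alongside returns to the main line, and the homodimer of F6 is removed by chromatography. Resolution as in step 5 gives the (1S,3aR,4S,6aR) cross-dimer F8. Exhaustive methylation (MeI, K2CO3, DMF) gives the mono-benzyl ether (1S,3aR,4S,6aR)-1-[3-(benzyloxy)-4,5-dimethoxyphenyl]-4-(3,4,5-trimethoxyphenyl)tetrahydro-1H,3H-furo[3,4-c]furan F9. Hydrogenolysis as in step 7 comes back to the route at 14.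

**Step 1.** Regiocontrol may be lost through alkylation at the para oxide or at both oxygens, and the dianion may be oxidised by air. The fallback sets out from 1 and protects the acidic para phenol first. Weak-base alkylation (allyl bromide, NaHCO3, DMF, 40 °C) should give 4-(allyloxy)-3-hydroxy-5-methoxybenzaldehyde F10. Benzylation of the remaining phenol (2, K2CO3, DMF) gives 4-(allyloxy)-3-(benzyloxy)-5-methoxybenzaldehyde F11. Deallylation with catalytic Pd(PPh3)4 and morpholine in THF comes back to the route at 4.

**Step 7.** Over-reduction may set in, with hydrogenolysis of the benzylic C7–O bonds of the bicycle before both benzyl ethers are gone. The fallback sets out from 1 and carries allyl in place of benzyl, so that no hydrogen is needed. The sequence is: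
- dianion alkylation with allyl bromide to 3-(allyloxy)-4-hydroxy-5-methoxybenzaldehyde F12;
- Wittig olefination with 5 to ethyl (E)-3-[3-(allyloxy)-4-hydroxy-5-methoxyphenyl]prop-2-enoate F13;
- DIBAL-H reduction to (E)-3-(allyloxy)-4-hydroxy-5-methoxycinnamyl alcohol F14;
- laccase dimerisation to racemic 1,4-bis[3-(allyloxy)-4-hydroxy-5-methoxyphenyl]tetrahydro-1H,3H-furo[3,4-c]furan F15;
- resolution to its (1S,3aR,4S,6aR) enantiomer F16;
- methylation to (1S,3aR,4S,6aR)-1,4-bis[3-(allyloxy)-4,5-dimethoxyphenyl]tetrahydro-1H,3H-furo[3,4-c]furan F17.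

Tsuji–Trost deallylation of F17 (catalytic Pd(PPh3)4, morpholine, THF, 20 °C) comes back to the route at 13.

## Further compounds

F1 | step 4 | (E)-3-[3-(benzyloxy)-4-hydroxy-5-methoxyphenyl]prop-2-enoic acid | COc1cc(/C=C/C(=O)O)cc(OCc2ccccc2)c1O
F2 | step 4 | rac-exo,exo-1,4-bis[3-(benzyloxy)-4-hydroxy-5-methoxyphenyl]tetrahydro-1H,3H-furo[3,4-c]furan-3,6-dione (one enantiomer drawn) | COc1cc([C@H]2OC(=O)[C@H]3[C@@H]2C(=O)O[C@@H]3c4cc(OC)c(O)c(OCc5ccccc5)c4)cc(OCc6ccccc6)c1O
F3 | step 4 | rac-2,3-bis{[3-(benzyloxy)-4-hydroxy-5-methoxyphenyl](hydroxy)methyl}butane-1,4-diol (one enantiomer drawn) | COc1cc([C@@H](O)[C@@H](CO)[C@H](CO)[C@H](O)c2cc(OC)c(O)c(OCc3ccccc3)c2)cc(OCc4ccccc4)c1O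
F4 | step 5 | bis[(1S)-camphanate] of 11 | COc1cc([C@H]2OC[C@H]3[C@@H]2CO[C@@H]3c4cc(OC)c(OC(=O)[C@@]56CC[C@@](C)(C(=O)O5)C6(C)C)c(OCc7ccccc7)c4)cc(OCc8ccccc8)c1OC(=O)[C@@]12CC[C@@](C)(C(=O)O1)C2(C)C
F5 | step 5 | bis[(1S)-camphanate] of the (1R,3aS,4R,6aS) antipode of 11 | COc1cc([C@@H]2OC[C@@H]3[C@H]2CO[C@H]3c4cc(OC)c(OC(=O)[C@@]56CC[C@@](C)(C(=O)O5)C6(C)C)c(OCc7ccccc7)c4)cc(OCc8ccccc8)c1OC(=O)[C@@]12CC[C@@](C)(C(=O)O1)C2(C)C
F6 | step 8 | sinapyl alcohol, (E)-4-hydroxy-3,5-dimethoxycinnamyl alcohol (commercial) | COc1cc(/C=C/CO)cc(OC)c1O
F7 | step 8 | rac-4-[4-(3-(benzyloxy)-4-hydroxy-5-methoxyphenyl)tetrahydro-1H,3H-furo[3,4-c]furan-1-yl]-2,6-dimethoxyphenol (one enantiomer drawn) | COc1cc([C@H]2OC[C@H]3[C@@H]2CO[C@@H]3c4cc(OC)c(O)c(OC)c4)cc(OCc5ccccc5)c1O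
F8 | step 8 | (1S,3aR,4S,6aR) enantiomer of F7 | COc1cc([C@H]2OC[C@H]3[C@@H]2CO[C@@H]3c4cc(OC)c(O)c(OC)c4)cc(OCc5ccccc5)c1O
F9 | step 8 | (1S,3aR,4S,6aR)-1-[3-(benzyloxy)-4,5-dimethoxyphenyl]-4-(3,4,5-trimethoxyphenyl)tetrahydro-1H,3H-furo[3,4-c]furan | COc1cc([C@H]2OC[C@H]3[C@@H]2CO[C@@H]3c4cc(OC)c(OC)c(OC)c4)cc(OCc5ccccc5)c1OC
F10 | step 1 | 4-(allyloxy)-3-hydroxy-5-methoxybenzaldehyde | COc1cc(C=O)cc(O)c1OCC=C
F11 | step 1 | 4-(allyloxy)-3-(benzyloxy)-5-methoxybenzaldehyde | COc1cc(C=O)cc(OCc2ccccc2)c1OCC=C
F12 | step 7 | 3-(allyloxy)-4-hydroxy-5-methoxybenzaldehyde | COc1cc(C=O)cc(OCC=C)c1O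
F13 | step 7 | ethyl (E)-3-[3-(allyloxy)-4-hydroxy-5-methoxyphenyl]prop-2-enoate | CCOC(=O)/C=C/c1cc(OC)c(O)c(OCC=C)c1
F14 | step 7 | (E)-3-(allyloxy)-4-hydroxy-5-methoxycinnamyl alcohol | OC/C=C/c1cc(OC)c(O)c(OCC=C)c1
F15 | step 7 | rac-(1S,3aR,4S,6aR)-1,4-bis[3-(allyloxy)-4-hydroxy-5-methoxyphenyl]tetrahydro-1H,3H-furo[3,4-c]furan (one enantiomer drawn) | COc1cc([C@H]2OC[C@H]3[C@@H]2CO[C@@H]3c4cc(OC)c(O)c(OCC=C)c4)cc(OCC=C)c1O
F16 | step 7 | (1S,3aR,4S,6aR)-1,4-bis[3-(allyloxy)-4-hydroxy-5-methoxyphenyl]tetrahydro-1H,3H-furo[3,4-c]furan (single enantiomer) | COc1cc([C@H]2OC[C@H]3[C@@H]2CO[C@@H]3c4cc(OC)c(O)c(OCC=C)c4)cc(OCC=C)c1O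
F17 | step 7 | (1S,3aR,4S,6aR)-1,4-bis[3-(allyloxy)-4,5-dimethoxyphenyl]tetrahydro-1H,3H-furo[3,4-c]furan | COc1cc([C@H]2OC[C@H]3[C@@H]2CO[C@@H]3c4cc(OC)c(OC)c(OCC=C)c4)cc(OCC=C)c1OC
A1 | alternative 1 | C2-symmetric bis-syn-aldol adduct of the succinyl bis-imide with two molecules of A3 | COc1cc([C@@H](O)[C@@H](C(=O)N2[C@@H](Cc3ccccc3)COC2=O)[C@H](C(=O)N4[C@@H](Cc5ccccc5)COC4=O)[C@H](O)c6cc(OC)c(OC)c(OCc7ccccc7)c6)cc(OCc8ccccc8)c1OC
A2 | alternative 1 | 1,4-bis[(S)-4-benzyl-2-oxooxazolidin-3-yl]butane-1,4-dione (succinyl bis-imide) | O=C(CCC(=O)N1[C@@H](Cc2ccccc2)COC1=O)N1[C@@H](Cc2ccccc2)COC1=O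
A3 | alternative 1 | 3-(benzyloxy)-4,5-dimethoxybenzaldehyde | COc1cc(C=O)cc(OCc2ccccc2)c1OC
A4 | alternative 1 | 2,3-bis{[3-(benzyloxy)-4,5-dimethoxyphenyl](hydroxy)methyl}butane-1,4-diol (tetraol from A1) | COc1cc([C@@H](O)[C@@H](CO)[C@H](CO)[C@H](O)c2cc(OC)c(OC)c(OCc3ccccc3)c2)cc(OCc4ccccc4)c1OC
A5 | alternative 2 | exo,exo-1-[3-(benzyloxy)-4,5-dimethoxyphenyl]-4-(3,4,5-trimethoxyphenyl)tetrahydro-1H,3H-furo[3,4-c]furan-3,6-dione | COc1cc([C@H]2OC(=O)[C@H]3[C@@H]2C(=O)O[C@@H]3c4cc(OC)c(OC)c(OC)c4)cc(OCc5ccccc5)c1OC
A6 | alternative 2 | 7-[3-(benzyloxy)-4,5-dimethoxyphenyl]-4-(3,4,5-trimethoxyphenyl)-3-oxabicyclo[3.2.0]heptane-2,6-dione | COc1cc([C@H]2C(=O)[C@H]3[C@@H]2C(=O)O[C@@H]3c4cc(OC)c(OC)c(OC)c4)cc(OCc5ccccc5)c1OC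
A7 | alternative 3 | (1S,3aR,4S,6aR)-1,4-bis[3-(benzyloxy)-4,5-dimethoxyphenyl]tetrahydro-1H,3H-furo[3,4-c]furan (same structure as 12) | COc1cc([C@H]2OC[C@H]3[C@@H]2CO[C@@H]3c4cc(OC)c(OC)c(OCc5ccccc5)c4)cc(OCc6ccccc6)c1OC
A8 | alternative 3 | (3aR,6aR)-tetrahydro-1H,3H-furo[3,4-c]furan-1,4-diyl diacetate (anomeric centres undefined) | CC(=O)OC1OC[C@H]2[C@@H]1COC2OC(C)=O
A9 | alternative 3 | potassium [3-(benzyloxy)-4,5-dimethoxyphenyl]trifluoroborate | COc1cc(cc(OCc2ccccc2)c1OC)[B-](F)(F)F.[K+]
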